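**Retrosynthetic overview**
1. Target 17 ⇐ dipotassium salt 16 (K⁺→H⁺ exchange) ⇐ 5‑O‑pivalate 15. Both S–O bonds come from SO3·pyridine: the aryl sulfate at the aldehyde stage, the benzylic sulfate after CHO → CH2OH.
2. Differentiating the two phenol oxygens: aldehyde 12 (4‑OH free, 5‑OPiv) ⇐ catechol aldehyde 9 by acidity‑guided 4‑O‑PMB protection, 5‑O‑pivaloylation and PMB removal.
3. 9 ⇐ vanillin 6 by two brominations (ortho to OH, then para to OMe) and O‑demethylation.
4. Key C–C disconnection: the aryl–benzylic carbon bond. Vanillin ⇐ guaiacol 1 + glyoxylic acid 2, by aldol‑type para addition of the phenolate to the aldehyde followed by oxidative decarboxylation.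
5. No ring is formed, because the benzene ring arrives with guaiacol.

**Assumption:** the target has no stereocentre, so no stereocontrol is needed. The free bis(hydrogen sulfate) is acid‑labile, so it is released only in the last step from its stable dipotassium salt.

**Step 1 (key C–C bond formation)**
Reactants: 1 guaiacol (2‑methoxyphenol); 2 glyoxylic acid (50 % aqueous solution)
Product: 4 (±)-4-hydroxy-3-methoxymandelic acid, via dienone aldol adduct 3 (not isolated)
Conditions: NaOH (2.2 equiv), H2O, 0 °C → rt, 24 h (1.5 equiv of 1); then HCl to pH 2, EtOAc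
Reagents that add atoms: none
Why: The guaiacolate acts as a vinylogous enolate whose para carbon adds to the highly electrophilic aldehyde of glyoxylate in an intermolecular aldol‑type addition (phenol hydroxyalkylation, Lederer–Manasse type) and the dienone 3 rearomatises, with low temperature and excess 1 suppressing ortho and double addition, and the racemic carbinol centre is erased in step 2.

**Step 2**
Reactants: 4 (±)-4-hydroxy-3-methoxymandelic acid
Product: 6 vanillin (4-hydroxy-3-methoxybenzaldehyde), via vanilloylformic acid 5 (not isolated)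
Conditions: air (O2), CuSO4 (10 mol %), aq NaOH, 95 °C; then HCl to pH 3, warm
Reagents that add atoms: none
Why: Oxidative decarboxylation, in which Cu‑catalysed aerobic oxidation of the benzylic α‑hydroxy acid gives the aryl glyoxylic acid 5, which loses CO2 on acidification because the p‑hydroxyaryl group stabilises the protonation/decarboxylation pathway.

**Step 3**
Reactants: 6 vanillin
Product: 7 5-bromovanillin (3-bromo-4-hydroxy-5-methoxybenzaldehyde)
Conditions: Br2 (1.05 equiv), MeOH, 0 °C → rt
Reagents that add atoms: bromine, BrBr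
Why: Electrophilic aromatic bromination goes to the only free position ortho to the strongly activating OH, since the para position carries CHO.

**Step 4**
Reactants: 7 5-bromovanillin
Product: 8 5,6-dibromovanillin (2,3-dibromo-4-hydroxy-5-methoxybenzaldehyde)
Conditions: Br2 (1.2 equiv), Fe powder (10 mol %), AcOH, rt → 50 °C
Reagents that add atoms: bromine, BrBr
Why: Lewis‑acid‑assisted electrophilic aromatic bromination in which the OMe group directs para to C6, rather than to the crowded C2 between OMe and CHO, and non‑aqueous AcOH disfavours ipso bromodeformylation.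

**Step 5**
Reactants: 8 5,6-dibromovanillin
Product: 9 2,3-dibromo-4,5-dihydroxybenzaldehyde
Conditions: BBr3 (2.5 equiv), CH2Cl2, −78 °C → rt; then H2O
Reagents that add atoms: none
Why: Lewis‑acid aryl methyl ether cleavage (BBr3 demethylation) proceeds by bromide attack on the O‑methyl of the boron‑complexed ether and leaves the aldehyde and aryl bromides untouched.

**Step 6**
Reactants: 9 2,3-dibromo-4,5-dihydroxybenzaldehyde
Product: 10 2,3-dibromo-5-hydroxy-4-[(4-methoxybenzyl)oxy]benzaldehyde
Conditions: PMBCl (1.05 equiv), NaHCO3 (1.5 equiv), NaI (0.3 equiv), DMF, 40 °C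
Reagents that add atoms: 4‑methoxybenzyl chloride, COc1ccc(CCl)cc1
Why: Williamson etherification under acidity control, because the weak base ionises only the 4‑OH (para to CHO, ortho to Br), so the monoanion is alkylated at O‑4 and the 5‑OH stays free.

**Step 7**
Reactants: 10 2,3-dibromo-5-hydroxy-4-[(4-methoxybenzyl)oxy]benzaldehyde
Product: 11 3,4-dibromo-5-formyl-2-[(4-methoxybenzyl)oxy]phenyl pivalate
Conditions: PivCl (1.3 equiv), Et3N, DMAP (cat.), CH2Cl2, 0 °C → rt
Reagents that add atoms: pivaloyl chloride, CC(C)(C)C(=O)Cl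
Why: DMAP‑catalysed O‑acylation of the only free phenol installs a bulky ester that survives borohydride, SO3·amine and bicarbonate work‑ups yet is removed by base, to which sulfate salts are inert.

**Step 8**
Reactants: 11 3,4-dibromo-5-formyl-2-[(4-methoxybenzyl)oxy]phenyl pivalate
Product: 12 3,4-dibromo-5-formyl-2-hydroxyphenyl pivalate
Conditions: TFA/CH2Cl2 (1:4), anisole (5 equiv), 0 °C → rt
Reagents that add atoms: none
Why: Acidolytic (SN1) PMB ether cleavage is easy because an acidic phenol leaves and anisole traps the cation by Friedel–Crafts alkylation, while the pivalate sits on the less acidic, less hindered oxygen and so has no driving force to migrate.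

**Step 9**
Reactants: 12 3,4-dibromo-5-formyl-2-hydroxyphenyl pivalate
Product: 13 potassium 2,3-dibromo-4-formyl-6-(pivaloyloxy)phenyl sulfate
Conditions: SO3·pyridine (3 equiv), pyridine, 45 °C; then cold aq KHCO3 to pH 8; SiO2 (CH2Cl2/MeOH) or C18
Reagents that add atoms: sulfur trioxide–pyridine complex, O=S(=O)([O-])[n+]1ccccc1; potassium hydrogen carbonate, [K+].OC(=O)[O-]
Why: O‑sulfation with an SO3–amine complex hits the only free OH, and doing it before the aldehyde is reduced means a p‑hydroxybenzyl sulfate (a quinone methide precursor) never exists.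

**Step 10**
Reactants: 13 potassium 2,3-dibromo-4-formyl-6-(pivaloyloxy)phenyl sulfate
Product: 14 potassium 2,3-dibromo-4-(hydroxymethyl)-6-(pivaloyloxy)phenyl sulfate
Conditions: KBH4 (0.6 equiv), MeOH, 0 °C, 30 min; aqueous work‑up at pH 7–8
Reagents that add atoms: none
Why: Chemoselective borohydride reduction of the aldehyde spares the hindered aryl pivalate, the sulfate monoanion and the C–Br bonds, and KBH4 keeps potassium as the only counter‑ion.

**Step 11**
Reactants: 14 potassium 2,3-dibromo-4-(hydroxymethyl)-6-(pivaloyloxy)phenyl sulfate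
Product: 15 dipotassium 2,3-dibromo-6-(pivaloyloxy)-4-[(sulfonatooxy)methyl]phenyl sulfate
Conditions: SO3·pyridine (2.5 equiv), DMF, 0 °C → rt; then cold aq KHCO3 to pH 8; C18
Reagents that add atoms: sulfur trioxide–pyridine complex, O=S(=O)([O-])[n+]1ccccc1; potassium hydrogen carbonate, [K+].OC(=O)[O-]
Why: O‑sulfation of the only remaining hydroxyl (a primary alcohol) gives a benzylic sulfate that resists ionisation because the ring carries two bromines and a para sulfate instead of a free para OH.

**Step 12**
Reactants: 15 dipotassium 2,3-dibromo-6-(pivaloyloxy)-4-[(sulfonatooxy)methyl]phenyl sulfate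
Product: 16 dipotassium 2,3-dibromo-6-hydroxy-4-[(sulfonatooxy)methyl]phenyl sulfate
Conditions: K2CO3 (2 equiv), MeOH, rt → 40 °C; then 1 M HCl to pH 7 at 0 °C; desalting on C18 or Sephadex LH‑20
Reagents that add atoms: none
Why: Base‑mediated transesterification (methanolysis) of the activated aryl ester leaves sulfate monoester anions untouched, and the liberated phenol is meta to the CH2OSO3⁻ group, so no quinone methide can expel the benzylic sulfate.

**Step 13**
Reactants: 16 dipotassium 2,3-dibromo-6-hydroxy-4-[(sulfonatooxy)methyl]phenyl sulfate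
Product: 17 2,3-dibromo-5-hydroxy-4-(sulfooxy)benzyl hydrogen sulfate (target)
Conditions: Dowex 50WX8 (H⁺ form, excess), H2O, 0–4 °C; eluate frozen at once and lyophilised, stored at −20 °C
Reagents that add atoms: none
Why: Cation exchange (K⁺ → H⁺) on a strong‑acid resin changes no covalent bond, and short cold contact with immediate freeze‑drying limits acid‑catalysed S–O solvolysis of the strongly acidic product.

**Compound list**
1 | guaiacol (2‑methoxyphenol) | COc1ccccc1O | starting material
2 | glyoxylic acid | O=CC(=O)O | starting material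
3 | 2‑hydroxy‑2‑(3‑methoxy‑4‑oxocyclohexa‑2,5‑dien‑1‑yl)acetic acid (dienone aldol adduct, transient stereoisomer mixture) | COC1=CC(C(O)C(=O)O)C=CC1=O | intermediate (not isolated)
4 | (±)‑4‑hydroxy‑3‑methoxymandelic acid (racemic) | COc1cc(C(O)C(=O)O)ccc1O | intermediate
5 | vanilloylformic acid ((4‑hydroxy‑3‑methoxyphenyl)glyoxylic acid) | COc1cc(C(=O)C(=O)O)ccc1O | intermediate (not isolated)
6 | vanillin | COc1cc(C=O)ccc1O | intermediate
7 | 5‑bromovanillin | COc1cc(C=O)cc(Br)c1O | intermediate
8 | 5,6‑dibromovanillin (2,3‑dibromo‑4‑hydroxy‑5‑methoxybenzaldehyde) | COc1cc(C=O)c(Br)c(Br)c1O | intermediate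
9 | 2,3‑dibromo‑4,5‑dihydroxybenzaldehyde | O=Cc1cc(O)c(O)c(Br)c1Br | intermediate
10 | 2,3‑dibromo‑5‑hydroxy‑4‑[(4‑methoxybenzyl)oxy]benzaldehyde | O=Cc1cc(O)c(OCc2ccc(OC)cc2)c(Br)c1Br | intermediate
11 | 3,4‑dibromo‑5‑formyl‑2‑[(4‑methoxybenzyl)oxy]phenyl pivalate | O=Cc1cc(OC(=O)C(C)(C)C)c(OCc2ccc(OC)cc2)c(Br)c1Br | intermediate
12 | 3,4‑dibromo‑5‑formyl‑2‑hydroxyphenyl pivalate | O=Cc1cc(OC(=O)C(C)(C)C)c(O)c(Br)c1Br | intermediate
13 | potassium 2,3‑dibromo‑4‑formyl‑6‑(pivaloyloxy)phenyl sulfate | [K+].[O-]S(=O)(=O)Oc1c(OC(=O)C(C)(C)C)cc(C=O)c(Br)c1Br | intermediate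
14 | potassium 2,3‑dibromo‑4‑(hydroxymethyl)‑6‑(pivaloyloxy)phenyl sulfate | [K+].[O-]S(=O)(=O)Oc1c(OC(=O)C(C)(C)C)cc(CO)c(Br)c1Br | intermediate
15 | dipotassium 2,3‑dibromo‑6‑(pivaloyloxy)‑4‑[(sulfonatooxy)methyl]phenyl sulfate | [K+].[K+].[O-]S(=O)(=O)OCc1cc(OC(=O)C(C)(C)C)c(OS(=O)(=O)[O-])c(Br)c1Br | intermediate
16 | dipotassium 2,3‑dibromo‑6‑hydroxy‑4‑[(sulfonatooxy)methyl]phenyl sulfate | [K+].[K+].[O-]S(=O)(=O)OCc1cc(O)c(OS(=O)(=O)[O-])c(Br)c1Br | intermediate
17 | 2,3‑dibromo‑5‑hydroxy‑4‑(sulfooxy)benzyl hydrogen sulfate (achiral) | O=S(=O)(O)OCc1cc(O)c(OS(=O)(=O)O)c(Br)c1Br | target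

**Total step count:** 13. **Longest linear sequence:** 13 (fully linear).

**Three steps most likely to fail, each with a fallback**

Step 6 (regioselective 4‑O‑alkylation): the bromine next to O‑4 may erode the selectivity. The fallback sets out from 9 and comes back at 12, so it replaces steps 6–8. It swaps kinetic alkylation selectivity for thermodynamic acyl selectivity. PivCl (2.5 equiv), Et3N and DMAP in CH2Cl2 convert 9 into 3,4‑dibromo‑5‑formyl‑1,2‑phenylene dipivalate F1. One equivalent of piperidine in THF at 0 °C then removes a single pivaloyl group. The ester of the more acidic 4‑OH is the more activated one. Any 4‑O‑acyl/5‑OH isomer equilibrates by O→O acyl shift under the basic conditions towards the better stabilised 4‑phenoxide, which is 12.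

Step 9 (sulfation of a hindered, electron‑poor phenol, with a polar product): the fallback sets out from 12 and comes back at 14, carrying the sulfate as a neutral protected diester. 2,2,2‑Trichloroethyl chlorosulfate, Et3N and DMAP in THF give the chromatographable 3,4‑dibromo‑5‑formyl‑2‑{[(2,2,2‑trichloroethoxy)sulfonyl]oxy}phenyl pivalate F2. NaBH4 in THF/MeOH at 0 °C reduces the aldehyde to 3,4‑dibromo‑5‑(hydroxymethyl)‑2‑{[(2,2,2‑trichloroethoxy)sulfonyl]oxy}phenyl pivalate F3. Zn dust and HCO2NH4 in MeOH at rt fragment the trichloroethyl group reductively, after the aldehyde is gone so that no pinacol coupling can occur. KHCO3 then exchanges ammonium for potassium to give 14.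

Step 13 (release of the labile free acid): the fallback sets out from 16 and comes back at 17, using precipitation metathesis in place of a resin. Ba(OAc)2 (1.0 equiv) in a little water followed by EtOH at 0 °C precipitates barium 2,3‑dibromo‑6‑hydroxy‑4‑[(sulfonatooxy)methyl]phenyl sulfate F4. The solid is suspended in ice water and titrated with exactly 1.00 equiv of H2SO4. The insoluble barium salt is centrifuged off and the supernatant, which never sees excess acid, is freeze‑dried to 17.

**Further compounds**
F1 | step 6 | 3,4‑dibromo‑5‑formyl‑1,2‑phenylene dipivalate | O=Cc1cc(OC(=O)C(C)(C)C)c(OC(=O)C(C)(C)C)c(Br)c1Br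
F2 | step 9 | 3,4‑dibromo‑5‑formyl‑2‑{[(2,2,2‑trichloroethoxy)sulfonyl]oxy}phenyl pivalate | O=Cc1cc(OC(=O)C(C)(C)C)c(OS(=O)(=O)OCC(Cl)(Cl)Cl)c(Br)c1Br
F3 | step 9 | 3,4‑dibromo‑5‑(hydroxymethyl)‑2‑{[(2,2,2‑trichloroethoxy)sulfonyl]oxy}phenyl pivalate | OCc1cc(OC(=O)C(C)(C)C)c(OS(=O)(=O)OCC(Cl)(Cl)Cl)c(Br)c1Br
F4 | step 13 | barium 2,3‑dibromo‑6‑hydroxy‑4‑[(sulfonatooxy)methyl]phenyl sulfate | [Ba+2].[O-]S(=O)(=O)OCc1cc(O)c(OS(=O)(=O)[O-])c(Br)c1Br
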